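**Assumption (chemistry):** the target has no stereocentre and no double bond. The stilbenes 8 and 14 are therefore carried as unseparated mixtures of geometric isomers, because hydrogenation removes the distinction.

## Analysis of the target

The target 19 is an achiral macrocyclic bis(bibenzyl): four benzene rings held in a 19-membered ring by two diaryl ether oxygens and two CH2CH2 bridges. Rings A and C each carry the bridge carbon at C1, free hydroxyls at C3 and C4, and the ether oxygen at C5. Ring B is a 1,4-phenylene bound through oxygen to C5 of ring A and through CH2CH2 to C1 of ring C; ring D is a 1,3-phenylene bound through oxygen to C5 of ring C and through CH2CH2 to C1 of ring A. Nothing stereochemical has to be set, but the two halves differ (para against meta phenylene), so the ring cannot be made by dimerisation. The sensitive groups are the two catechols, each part of a contiguous 1,2,3-trioxygenated array that oxidises easily to an ortho-quinone in base and air. The difficulties are the closure of the large ring, two diaryl ethers at carbons flanked by oxygen, and three neighbouring oxygens on each of rings A and C that must end up differentiated. The strategy rests on one feature: the C4 hydroxyl of rings A and C has the ether at C5 on one side and the bridge at C1 in the para position. In a macrocycle lacking the C3 oxygens, C3 is therefore the only hydrogen-bearing carbon ortho or para to each phenol. A phenol-directed formylation must land there, and the formyl group can then be exchanged for hydroxyl.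

## Retrosynthetic reasoning

**C3–O bonds of rings A and C (19 to 17).** Both C3 hydroxyls are removed and replaced by formyl groups, giving the bis-salicylaldehyde 17. The forward reaction is a double Dakin oxidation passing through the bis-formate 18. Cutting here means the macrocycle is built with two fewer oxygens and without the crowded 1,2,3-pattern, and the last step needs no protecting group. The forward step must make aryl migration win over hydride migration at both sites and leave the catechols intact.

**C3–CHO bonds (17 to 16).** The formyl groups are removed to give the bisphenol 16. The forward reaction is a magnesium phenoxide ortho-formylation, which has only C3 available on each phenol ring. Rings B and D carry no hydroxyl and are not addressed.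

**O–CH3 bonds and bridge saturation (16 to 15 to 14).** The phenols of 16 are traced to the dimethyl ether 15, so the C4 oxygens travel as methyl ethers through all base-mediated steps. The saturated bridge between rings D and A in 15 is traced to the stilbene 14, so the ring can be closed by olefination.

**The D–A bridge (14 to 12, then 11 and 10).** The ring is opened at the double bond between the benzylic carbon on C1 of ring A and the benzylic carbon of ring D. This gives the ylide aldehyde 13, generated from the phosphonium salt 12. The cut is placed here and not at an ether oxygen because an olefination tolerates high dilution far better than a copper-mediated etherification. The two reacting ends also arrive without protecting groups: the aldehyde on ring A comes with the last building block, and the hydroxymethyl group on ring D has been carried unchanged. Salt 12 comes from bromide 11, and 11 from the alcohol 10.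

**C5(ring A)–O bond (10 to 9 and 4).** The ether between rings A and B is cut to the phenol 9 and the bromoaldehyde 4. The forward Ullmann coupling must arylate the phenol and leave the primary alcohol alone.

**The B–C bridge (9 to 8, then 6 and 3).** The bibenzyl of 9 is traced to the stilbene 8, whose benzyl ether masks the ring B phenol. One hydrogenation then saturates the bridge and frees the phenol. Stilbene 8 is cut at the double bond into aldehyde 6 and phosphonium salt 3, which reacts through its ylide 7.

**C5(ring C)–O bond and the salt (6 to 4 and 5; 3 to 1 and 2).** The ether between rings C and D is cut to a second molecule of 4 and the phenol 5. The same bromoaldehyde thus supplies both oxygenated rings. Salt 3 comes from the benzylic chloride 1 and the phosphine 2.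

## Alternatives that were turned down

**Alternative 1:** The bond between C1 of ring C and its bridge carbon is cut. The open-chain precursor A1 has ring C as a 3,4-dimethoxy-5-aryloxybenzoyl chloride and ring B as a para-vinyl group. Forward, Pd(OAc)2 and N-ethylmorpholine in hot xylene insert zerovalent palladium into the C–Cl bond, carbon monoxide is lost, and the aryl–palladium species adds to the styrene terminus. β-Hydride elimination closes the 19-membered ring as the tetra-O-methyl (E)-stilbene A2. Hydrogenation and fourfold demethylation would follow.
- For: all six oxygens come from gallate-type building blocks, so no late oxidation touches a catechol. On this point it is stronger than the chosen route.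
- Against: the decarbonylative Heck reaction is an intermolecular coupling run above 120 °C. At the dilution a large ring demands, the bimolecular-in-palladium steps slow down while catalyst decomposition does not. The reaction can only give the E olefin, whereas a Wittig closure can escape through whichever geometry the ring prefers. Each oxygenated ring would need a gallate differentiated into two methyl ethers and one hindered aryl ether, so the fragments are longer to make.
- Comparison: the chosen route offers in its place a ring closure of a type established for this family, one purchased aldehyde used twice, and its single uncertain oxidation at the very end.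

**Alternative 2:** The C4–O bonds of rings A and C are cut. The precursor A3 is a macrocycle with MOM ethers at C3 and hydrogen at C4. Forward, n-BuLi with TMEDA would remove the C4 proton of each ring, which sits between the MOM ether and the aryl ether. B(OMe)3 and then alkaline H2O2 would give the C4 phenols of A4, and acid would then remove the MOM groups.
- For: the regiochemical logic is as strong as that of the chosen route, since a proton between two oxygen substituents is the most acidic on the ring.
- Against: a doubly lithiated macrocycle is required, and the second metalation is slower and prone to aggregation. C2 of rings A and C and the positions ortho to the ether oxygens on rings B and D compete. The 3,5-dioxygenated building blocks must be desymmetrised into one MOM ether and one aryl ether, and a final deprotection is added.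
- Comparison: the chosen route fixes the site by substitution, not by relative acidity, uses reagents that tolerate the whole molecule, and ends without a protecting group.

**Alternative 3:** The C5(ring A)–O bond is cut. The open-chain precursor A5 has a free phenol on ring B and ring A as a 5-fluoro-4-formyl-3-methoxy ring. Forward, Cs2CO3 in DMF lets the phenoxide displace fluoride ortho to the formyl group. This closes the ring as the macrocyclic aldehyde A6, whose formyl group is later oxidised to the C4 hydroxyl before demethylation.
- For: an SNAr etherification is irreversible, gives no geometric isomers and leaves no phosphine oxide, and the activating group becomes a wanted oxygen. As a ring closure it is arguably more reliable than a Wittig reaction.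
- Against: one ortho formyl group is a modest activator on a ring that also carries a methoxy and an alkyl group. Long heating at high dilution would expose the aldehyde to base. Rings A and C would need two different multi-step fragments, one of them again a gallate with a hindered Ullmann ether. The later oxidation of a 2,6-disubstituted, non-phenolic aldehyde needs a peracid.
- Comparison: the chosen route treats both oxygenated rings alike, from one commercial aldehyde, and oxidises both sites in one operation.

Key step: step 12

## Route

Step 1
Reactants: 1 4-benzyloxybenzyl chloride; 2 triphenylphosphine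
Product: 3 (4-benzyloxybenzyl)triphenylphosphonium chloride
Conditions: toluene, reflux
Reagents that add atoms: none
Why: SN2 quaternisation of the phosphine by a benzylic chloride (phosphonium salt formation); the salt should crystallise from toluene and be used without chromatography.

Step 2
Reactants: 4 3-bromo-4-methoxybenzaldehyde; 5 3-hydroxybenzyl alcohol
Product: 6 3-[3-(hydroxymethyl)phenoxy]-4-methoxybenzaldehyde
Conditions: CuI (10 mol %), picolinic acid (20 mol %), K3PO4, DMSO, 90 °C, Ar
Reagents that add atoms: none
Why: Ullmann-type copper-catalysed O-arylation; K3PO4 ionises the phenol but not the primary alcohol, so only the phenoxide enters the copper cycle, and the aldehyde, which has no α-hydrogen, tolerates the weak base.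

Step 3
Reactants: 6 3-[3-(hydroxymethyl)phenoxy]-4-methoxybenzaldehyde; 3 (4-benzyloxybenzyl)triphenylphosphonium chloride
Product: 8 [3-[5-[2-(4-benzyloxyphenyl)ethenyl]-2-methoxyphenoxy]phenyl]methanol (mixture of E and Z isomers), via benzylic ylide 7 (not isolated)
Conditions: K2CO3, 18-crown-6 (cat.), CH2Cl2, reflux
Reagents that add atoms: none
Why: Wittig olefination with a semi-stabilised benzylic ylide generated under solid–liquid phase transfer; carbonate does not deprotonate the benzylic alcohol, and the expected mixture of olefin isomers is of no consequence.

Step 4
Reactants: 8 [3-[5-[2-(4-benzyloxyphenyl)ethenyl]-2-methoxyphenoxy]phenyl]methanol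
Product: 9 4-[2-[3-[3-(hydroxymethyl)phenoxy]-4-methoxyphenyl]ethyl]phenol
Conditions: H2 (1 atm), 10% Pd/C, EtOAc, rt
Reagents that add atoms: none
Why: Heterogeneous catalytic hydrogenation saturates the stilbene and hydrogenolyses the aryl benzyl ether in one operation; in neutral EtOAc the primary benzylic alcohol on ring D is a far slower hydrogenolysis substrate and should survive if the reaction is stopped at the calculated uptake.

Step 5
Reactants: 9 4-[2-[3-[3-(hydroxymethyl)phenoxy]-4-methoxyphenyl]ethyl]phenol; 4 3-bromo-4-methoxybenzaldehyde
Product: 10 3-[4-[2-[3-[3-(hydroxymethyl)phenoxy]-4-methoxyphenyl]ethyl]phenoxy]-4-methoxybenzaldehyde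
Conditions: CuI (10 mol %), picolinic acid (20 mol %), K3PO4, DMSO, 90 °C, Ar
Reagents that add atoms: none
Why: Second Ullmann etherification, now with an unhindered para-alkylphenoxide, a better nucleophile than that of step 2; the primary alcohol again stays un-ionised and the aldehyde of ring A is brought in unprotected.

Step 6
Reactants: 10 3-[4-[2-[3-[3-(hydroxymethyl)phenoxy]-4-methoxyphenyl]ethyl]phenoxy]-4-methoxybenzaldehyde
Product: 11 3-[4-[2-[3-[3-(bromomethyl)phenoxy]-4-methoxyphenyl]ethyl]phenoxy]-4-methoxybenzaldehyde
Conditions: PBr3, CH2Cl2, 0 °C
Reagents that add atoms: phosphorus tribromide, BrP(Br)Br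
Why: Conversion of a primary benzylic alcohol into the bromide through its phosphite ester, with SN2 displacement by bromide; the aryl aldehyde, methyl ethers and diaryl ethers are inert to PBr3 at 0 °C.

Step 7
Reactants: 11 3-[4-[2-[3-[3-(bromomethyl)phenoxy]-4-methoxyphenyl]ethyl]phenoxy]-4-methoxybenzaldehyde; 2 triphenylphosphine
Product: 12 [3-[5-[2-[4-(5-formyl-2-methoxyphenoxy)phenyl]ethyl]-2-methoxyphenoxy]benzyl]triphenylphosphonium bromide
Conditions: toluene, 90 °C
Reagents that add atoms: none
Why: SN2 quaternisation of the phosphine by the benzylic bromide; the neutral phosphine does not attack the aryl aldehyde, and precipitation of the salt withdraws it from the hot solution.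

Step 8
Reactants: 12 [3-[5-[2-[4-(5-formyl-2-methoxyphenoxy)phenyl]ethyl]-2-methoxyphenoxy]benzyl]triphenylphosphonium bromide
Product: 14 macrocyclic stilbene (19-membered ring; OMe at C4 of rings A and C; CH=CH between C1 of ring A and ring D; mixture of E and Z isomers), via ylide aldehyde 13 (not isolated)
Conditions: NaOMe, CH2Cl2, rt, slow addition of 12 (final concentration about 2 mM)
Reagents that add atoms: none
Why: Intramolecular Wittig macrocyclisation under pseudo-high dilution: each portion of salt is deprotonated and cyclises before the next arrives, so ring closure should outrun chain growth. The 19-membered ring is large and free of transannular strain, and this type of closure is established for macrocyclic bis(bibenzyl)s.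

Step 9
Reactants: 14 macrocyclic stilbene
Product: 15 macrocyclic bis(bibenzyl) dimethyl ether (OMe at C4 of rings A and C; C3 unsubstituted)
Conditions: H2 (1 atm), 10% Pd/C, EtOAc/THF, rt
Reagents that add atoms: none
Why: Catalytic hydrogenation of the stilbene double bond; both olefin isomers converge on one product, and aryl methyl ethers and diaryl ethers are not hydrogenolysed.

Step 10
Reactants: 15 macrocyclic bis(bibenzyl) dimethyl ether
Product: 16 macrocyclic bisphenol (OH at C4 of rings A and C; C3 unsubstituted)
Conditions: BBr3, CH2Cl2, −78 °C to rt; then H2O
Reagents that add atoms: none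
Why: Lewis-acid cleavage of aryl methyl ethers: boron binds the methoxy oxygen and bromide attacks the methyl carbon (SN2); the diaryl ethers offer no sp3 carbon on oxygen and stay intact.

Step 11
Reactants: 16 macrocyclic bisphenol
Product: 17 macrocyclic bis-salicylaldehyde (CHO at C3 and OH at C4 of rings A and C)
Conditions: MgCl2, Et3N, (CH2O)n, MeCN, reflux; then 1 M HCl
Reagents that add atoms: paraformaldehyde (as formaldehyde), C=O
Why: Casnati–Skattebøl ortho-formylation: the magnesium phenoxide binds formaldehyde and delivers it to the ortho carbon through a six-membered transition state, and a second formaldehyde oxidises the resulting benzylic alkoxide by hydride transfer. C5 carries the ether and C1 the bridge, so C3 is the only site available, and rings B and D have no phenol to direct the reagent.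

Step 12
Reactants: 17 macrocyclic bis-salicylaldehyde
Product: 19 target CNP0511668.0 (OH at C3 and C4 of rings A and C), via bis-formate 18 (not isolated)
Conditions: 30% H2O2, NaOH, degassed THF/H2O, 0 °C to rt, Ar; then Na2SO3, 1 M HCl
Reagents that add atoms: hydrogen peroxide, OO
Why: Dakin oxidation: NaOH turns each salicylaldehyde into its phenoxide and H2O2 into hydroperoxide, which adds to the formyl carbon; in the tetrahedral adduct the aryl group shifts from carbon to the proximal peroxide oxygen with loss of hydroxide (a Baeyer–Villiger-type 1,2-shift) to give the aryl formates of 18, which are saponified in the same medium. The closest known reaction is the conversion of 2-hydroxy-3-alkoxybenzaldehydes into 3-alkoxycatechols by alkaline H2O2, which has the same substitution around the reacting carbon. No ring is closed and no stereocentre is formed; two C3–O bonds are made. The selectivity needed is aryl over hydride migration, because hydride shift would give the salicylic acid; the ortho phenoxide at C4 pushes electron density onto the migrating carbon C3 and raises its migratory aptitude far above that of hydrogen. Chemoselectivity comes from the substrate, since rings B and D and the bridges offer nothing that hydroperoxide attacks. The catechols are the fragile part: a small excess of peroxide, low temperature, exclusion of air, a sulfite quench and prompt acidification should keep them from ortho-quinone formation.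

## Compound list

1 | 4-benzyloxybenzyl chloride | ClCc1ccc(OCc2ccccc2)cc1 | starting material
2 | triphenylphosphine | c1ccc(cc1)P(c1ccccc1)c1ccccc1 | starting material
3 | (4-benzyloxybenzyl)triphenylphosphonium chloride | [Cl-].c1ccc(cc1)COc1ccc(cc1)C[P+](c1ccccc1)(c1ccccc1)c1ccccc1 | intermediate
4 | 3-bromo-4-methoxybenzaldehyde | COc1ccc(C=O)cc1Br | starting material
5 | 3-hydroxybenzyl alcohol | OCc1cccc(O)c1 | starting material
6 | 3-[3-(hydroxymethyl)phenoxy]-4-methoxybenzaldehyde | COc1ccc(C=O)cc1Oc1cccc(CO)c1 | intermediate
7 | (4-benzyloxybenzylidene)triphenylphosphorane (benzylic ylide, not isolated) | c1ccc(cc1)COc1ccc(cc1)C=P(c1ccccc1)(c1ccccc1)c1ccccc1 | intermediate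
8 | [3-[5-[2-(4-benzyloxyphenyl)ethenyl]-2-methoxyphenoxy]phenyl]methanol (E/Z mixture, drawn without olefin geometry) | COc1ccc(C=Cc2ccc(OCc3ccccc3)cc2)cc1Oc1cccc(CO)c1 | intermediate
9 | 4-[2-[3-[3-(hydroxymethyl)phenoxy]-4-methoxyphenyl]ethyl]phenol | COc1ccc(CCc2ccc(O)cc2)cc1Oc1cccc(CO)c1 | intermediate
10 | 3-[4-[2-[3-[3-(hydroxymethyl)phenoxy]-4-methoxyphenyl]ethyl]phenoxy]-4-methoxybenzaldehyde | COc1ccc(C=O)cc1Oc1ccc(cc1)CCc1ccc(OC)c(c1)Oc1cccc(CO)c1 | intermediate
11 | 3-[4-[2-[3-[3-(bromomethyl)phenoxy]-4-methoxyphenyl]ethyl]phenoxy]-4-methoxybenzaldehyde | COc1ccc(C=O)cc1Oc1ccc(cc1)CCc1ccc(OC)c(c1)Oc1cccc(CBr)c1 | intermediate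
12 | [3-[5-[2-[4-(5-formyl-2-methoxyphenoxy)phenyl]ethyl]-2-methoxyphenoxy]benzyl]triphenylphosphonium bromide | [Br-].COc1ccc(C=O)cc1Oc1ccc(cc1)CCc1ccc(OC)c(c1)Oc1cccc(C[P+](c2ccccc2)(c2ccccc2)c2ccccc2)c1 | intermediate
13 | ylide aldehyde derived from 12 (not isolated) | COc1ccc(C=O)cc1Oc1ccc(cc1)CCc1ccc(OC)c(c1)Oc1cccc(C=P(c2ccccc2)(c2ccccc2)c2ccccc2)c1 | intermediate
14 | macrocyclic stilbene: 19-membered ring, OMe at C4 of rings A and C, CH=CH between C1 of ring A and ring D (E/Z mixture, drawn without olefin geometry) | COc1ccc2cc1Oc1ccc(cc1)CCc1ccc(OC)c(c1)Oc1cccc(c1)C=C2 | intermediate
15 | macrocyclic bis(bibenzyl) dimethyl ether: OMe at C4 of rings A and C, C3 unsubstituted | COc1ccc2cc1Oc1ccc(cc1)CCc1ccc(OC)c(c1)Oc1cccc(c1)CC2 | intermediate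
16 | macrocyclic bisphenol: OH at C4 of rings A and C, C3 unsubstituted | Oc1ccc2cc1Oc1ccc(cc1)CCc1ccc(O)c(c1)Oc1cccc(c1)CC2 | intermediate
17 | macrocyclic bis-salicylaldehyde: CHO at C3 and OH at C4 of rings A and C | O=Cc1cc2cc(c1O)Oc1ccc(cc1)CCc1cc(C=O)c(O)c(c1)Oc1cccc(c1)CC2 | intermediate
18 | macrocyclic bis-formate: OCHO at C3 and OH at C4 of rings A and C (not isolated) | O=COc1cc2cc(c1O)Oc1ccc(cc1)CCc1cc(OC=O)c(O)c(c1)Oc1cccc(c1)CC2 | intermediate
19 | CNP0511668.0: OH at C3 and C4 of rings A and C | Oc1cc2cc(c1O)Oc1ccc(cc1)CCc1cc(O)c(O)c(c1)Oc1cccc(c1)CC2 | target

## Step count and least certain steps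

Total step count: 12. Longest linear sequence: 11 steps (steps 2 to 12, from 4 and 5); step 1 is a one-step side branch.

**Step 12 (the key step).** The likely failure is over-oxidation of the electron-rich catechol rings by peroxide in base, giving ortho-quinones and ring-opened acids. A lesser risk is a stall after one of the two sites, leaving a mono-aldehyde. The fallback keeps the disconnection but takes the C4 oxygens through the oxidation as ethers, so that no free catechol meets an oxidant. It sets out from 17 and comes back at 19:
- BnBr and K2CO3 in DMF should give the bis-benzyl ether dialdehyde F1.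
- mCPBA in CH2Cl2 (Baeyer–Villiger oxidation of an ortho-alkoxybenzaldehyde) should give the bis-formate F2.
- K2CO3 in MeOH should cleave the formates to the C4-benzylated bis-phenol F3.
- H2 over 10% Pd/C in EtOAc should remove both benzyl groups under neutral, non-oxidising conditions and give 19.

**Step 8.** Intermolecular olefination may compete with ring closure and give linear and cyclic oligomers if the stationary concentration of the ylide is not kept low; adventitious water would hydrolyse the ylide. The fallback changes the ring-closing reaction and sets out from 10, coming back at 14. MnO2 in CH2Cl2 should oxidise the benzylic alcohol to the dialdehyde F4. An intramolecular McMurry coupling (low-valent titanium from TiCl4 and Zn, pyridine, THF, reflux, slow addition) should then join the two formyl carbons to give 14.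

**Step 11.** The second formylation may lag behind the first, because the mono-aldehyde chelates magnesium strongly. Prolonged heating with formaldehyde risks O-methoxymethylation and methylene bridging between electron-rich rings. The fallback places the formyl group through a halogen and sets out from 16, coming back at 17:
- NBS with catalytic i-Pr2NH in CH2Cl2 at 0 °C should brominate the only free ortho carbon of each phenol to give the dibromide F5.
- MOMCl and i-Pr2NEt should give the bis-MOM ether F6.
- Bromine–lithium exchange with n-BuLi in THF at −78 °C and quenching with DMF should give the bis-MOM dialdehyde F7.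
- HCl in MeOH should remove the MOM groups to give 17.

**Step 2.** The electron-rich, ortho-substituted bromide may undergo slow oxidative addition, so that hydrodebromination and side reactions of the benzylic alcohol at 90 °C gain ground. The same concern applies in weaker form to step 5. The fallback reverses the polarity of the ether formation and works at room temperature. It sets out from 5 and comes back at 6: a Chan–Lam–Evans coupling of the phenol of 5 with purchased 5-formyl-2-methoxyphenylboronic acid F8 (Cu(OAc)2, pyridine, 4 Å molecular sieves, CH2Cl2, air) should give 6 directly. The aliphatic hydroxyl is a much poorer partner than the phenol under these conditions.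

## Further compounds

F1 | step 12 | bis-benzyl ether of 17 (OBn at C4 and CHO at C3 of rings A and C) | O=Cc1cc2cc(c1OCc1ccccc1)Oc1ccc(cc1)CCc1cc(C=O)c(OCc3ccccc3)c(c1)Oc1cccc(c1)CC2
F2 | step 12 | bis-formate with OBn at C4 and OCHO at C3 of rings A and C | O=COc1cc2cc(c1OCc1ccccc1)Oc1ccc(cc1)CCc1cc(OC=O)c(OCc3ccccc3)c(c1)Oc1cccc(c1)CC2
F3 | step 12 | 4-O-benzyl-protected target (OBn at C4 and OH at C3 of rings A and C) | Oc1cc2cc(c1OCc1ccccc1)Oc1ccc(cc1)CCc1cc(O)c(OCc3ccccc3)c(c1)Oc1cccc(c1)CC2
F4 | step 8 | 3-[4-[2-[3-(3-formylphenoxy)-4-methoxyphenyl]ethyl]phenoxy]-4-methoxybenzaldehyde | COc1ccc(C=O)cc1Oc1ccc(cc1)CCc1ccc(OC)c(c1)Oc1cccc(C=O)c1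
F5 | step 11 | dibromo bisphenol (Br at C3 and OH at C4 of rings A and C) | Brc1cc2cc(c1O)Oc1ccc(cc1)CCc1cc(Br)c(O)c(c1)Oc1cccc(c1)CC2
F6 | step 11 | bis-MOM ether of the dibromide (Br at C3 and OMOM at C4 of rings A and C) | Brc1cc2cc(c1OCOC)Oc1ccc(cc1)CCc1cc(Br)c(OCOC)c(c1)Oc1cccc(c1)CC2
F7 | step 11 | bis-MOM ether of 17 (CHO at C3 and OMOM at C4 of rings A and C) | O=Cc1cc2cc(c1OCOC)Oc1ccc(cc1)CCc1cc(C=O)c(OCOC)c(c1)Oc1cccc(c1)CC2
F8 | step 2 | 5-formyl-2-methoxyphenylboronic acid (purchased) | COc1ccc(C=O)cc1B(O)O
A1 | alternative 1 | open-chain aroyl chloride with a para-vinyl group on ring B | COc1cc(CCc2cccc(Oc3cc(C(Cl)=O)cc(OC)c3OC)c2)cc(Oc2ccc(C=C)cc2)c1OC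
A2 | alternative 1 | tetra-O-methyl macrocyclic (E)-stilbene | COc1cc2cc(c1OC)Oc1ccc(cc1)/C=C/c1cc(OC)c(OC)c(c1)Oc1cccc(c1)CC2
A3 | alternative 2 | macrocycle with OMOM at C3 and hydrogen at C4 of rings A and C | COCOc1cc2cc(c1)Oc1ccc(cc1)CCc1cc(OCOC)cc(c1)Oc1cccc(c1)CC2
A4 | alternative 2 | bis-MOM ether of the target with both C4 hydroxyls free | COCOc1cc2cc(c1O)Oc1ccc(cc1)CCc1cc(OCOC)c(O)c(c1)Oc1cccc(c1)CC2
A5 | alternative 3 | open-chain phenol with a 5-fluoro-4-formyl-3-methoxy ring A | COc1cc(CCc2cccc(Oc3cc(CCc4ccc(O)cc4)cc(OC)c3OC)c2)cc(F)c1C=O
A6 | alternative 3 | macrocyclic aldehyde with formyl at C4 of ring A | COc1cc2cc(c1C=O)Oc1ccc(cc1)CCc1cc(OC)c(OC)c(c1)Oc1cccc(c1)CC2
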